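**Strategy**

Everything rests on cutting C3–C4 of the dihydropyranone ring C as a C3=C4 double bond. The acyloin O=C4–C3(OH) is the Rubottom retron of a 4-silyloxy-2H-chromene, and this cyclic silyl enol ether is closed by ring-closing metathesis between the silyl enol ether of a ring A acetophenone (C4, already carrying its oxygen) and the vinyl group (C3) of a branched allylic aryl ether. In one operation ring C is forged with the C4 oxygen in place and an alkene poised for face-selective oxygenation at C3. The precursor is an acyclic 1,7-diene whose only stereocentre, C2, comes from iridium-catalysed allylic etherification; the prenyl ether is present from step 1.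

Key step: step 5

Assumption: the ligand antipode written in step 3 is the one taken to deliver the S ether; should a model reaction show the opposite sense, its mirror image is used with nothing else changed.

**Route**

Step 1
Reactants: 1 2',4',6'-trihydroxyacetophenone; 2 prenyl bromide (1-bromo-3-methylbut-2-ene)
Product: 3 1-[2,6-dihydroxy-4-(3-methylbut-2-en-1-yloxy)phenyl]ethan-1-one
Conditions: K2CO3 (1.0 equiv), acetone, reflux
Reagents that add atoms: none
Why: Williamson etherification (SN2) should take place at the para hydroxyl, the most acidic one and the only one not hydrogen-bonded to the acetyl group.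

Step 2
Reactants: 4 tert-butyldimethyl(4-vinylphenoxy)silane; 5 allyl methyl carbonate (3 equiv)
Product: 6 (E)-3-[4-(tert-butyldimethylsilyloxy)phenyl]prop-2-en-1-yl methyl carbonate
Conditions: second-generation Grubbs catalyst RuCl2(=CHPh)(H2IMes)(PCy3) (2 mol %), CH2Cl2, 40 °C
Reagents that add atoms: none
Why: Olefin cross-metathesis of a styrene with an excess of the allylic carbonate should give the E-cinnamyl carbonate under thermodynamic control.

Step 3
Reactants: 3 1-[2,6-dihydroxy-4-(3-methylbut-2-en-1-yloxy)phenyl]ethan-1-one (1.2 equiv); 6 (E)-3-[4-(tert-butyldimethylsilyloxy)phenyl]prop-2-en-1-yl methyl carbonate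
Product: 8 1-[2-({(1S)-1-[4-(tert-butyldimethylsilyloxy)phenyl]prop-2-en-1-yl}oxy)-6-hydroxy-4-(3-methylbut-2-en-1-yloxy)phenyl]ethan-1-one, via lithium phenoxide 7 (not isolated)
Conditions: LiN(SiMe3)2 (1.2 equiv), THF, 0 °C; then 6, [Ir(cod)Cl]2 (2 mol %), (Sa,Sc,Sc)-O,O'-(1,1'-binaphthalene-2,2'-diyl) N,N-bis(1-phenylethyl)phosphoramidite (4 mol %), THF, 50 °C; aqueous work-up
Reagents that add atoms: none
Why: Iridium-catalysed asymmetric allylic etherification, in which outer-sphere attack of phenoxide 7 on the more substituted terminus of the cyclometalated iridium allyl complex should give the branched ether, the phosphoramidite ligand setting C2 as S (the same arrangement is numbered 2R once C3 bears oxygen), while the second ortho hydroxyl stays chelated to the acetyl group.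

Step 4
Reactants: 8 1-[2-({(1S)-1-[4-(tert-butyldimethylsilyloxy)phenyl]prop-2-en-1-yl}oxy)-6-hydroxy-4-(3-methylbut-2-en-1-yloxy)phenyl]ethan-1-one
Product: 9 tert-butyl({1-[2-({(1S)-1-[4-(tert-butyldimethylsilyloxy)phenyl]prop-2-en-1-yl}oxy)-6-(tert-butyldimethylsilyloxy)-4-(3-methylbut-2-en-1-yloxy)phenyl]ethenyl}oxy)dimethylsilane
Conditions: TBSOTf (2.5 equiv), Et3N (5 equiv), CH2Cl2, −78 to 0 °C
Reagents that add atoms: tert-butyldimethylsilyl trifluoromethanesulfonate, CC(C)(C)[Si](C)(C)OS(=O)(=O)C(F)(F)F
Why: Soft enolisation and O-silylation with a silyl triflate and an amine (silyl enol ether formation) should turn the methyl ketone into the 1,1-disubstituted enol ether and cap the remaining phenol in the same flask, C2 being neither acidic nor involved.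

Step 5
Reactants: 9 tert-butyl({1-[2-({(1S)-1-[4-(tert-butyldimethylsilyloxy)phenyl]prop-2-en-1-yl}oxy)-6-(tert-butyldimethylsilyloxy)-4-(3-methylbut-2-en-1-yloxy)phenyl]ethenyl}oxy)dimethylsilane
Product: 10 (2S)-4,5-bis(tert-butyldimethylsilyloxy)-2-[4-(tert-butyldimethylsilyloxy)phenyl]-7-(3-methylbut-2-en-1-yloxy)-2H-chromene
Conditions: second-generation Grubbs catalyst RuCl2(=CHPh)(H2IMes)(PCy3) (5 mol %), CH2Cl2 (0.005 M), 40 °C, argon, exclusion of light
Reagents that add atoms: none
Why: The ruthenium benzylidene should first exchange with the unhindered monosubstituted vinyl group at C3, and the resulting C3 alkylidene then adds in a [2+2] sense to the 1,1-disubstituted silyl enol ether at C4, cycloreversion of the ruthenacyclobutane releasing ethene and the C3=C4 bond. The closest known reaction type is ring-closing olefin metathesis of an acyclic silyl enol ether with a terminal alkene to a cyclic silyl enol ether, applied here to an aryl ketone enol ether. Ring C, the only ring formed, is closed as a six-membered ring by intramolecular alkene metathesis of a 1,7-diene whose two termini are held ortho to each other on ring A. No stereocentre is created, and C2 takes part in no bond that is made or broken, so its S configuration should be carried over unchanged. The step needs chemoselectivity for the two terminal alkenes over the trisubstituted prenyl alkene and ring closure over oligomerisation, which the low metathesis reactivity of the prenyl group, the ortho preorganisation and high dilution should secure. The product holds the C4 oxygen as an enol ether, so the C3 hydroxyl can be delivered next under control of C2.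

Step 6
Reactants: 10 (2S)-4,5-bis(tert-butyldimethylsilyloxy)-2-[4-(tert-butyldimethylsilyloxy)phenyl]-7-(3-methylbut-2-en-1-yloxy)-2H-chromene
Product: 12 (2R,3R)-3,5-dihydroxy-2-(4-hydroxyphenyl)-7-(3-methylbut-2-en-1-yloxy)-2,3-dihydro-4H-chromen-4-one (7-prenyloxyaromadendrin), via silyloxy epoxide 11 (not isolated)
Conditions: dimethyldioxirane (1.05 equiv, acetone solution), CH2Cl2, −78 °C; then Bu4NF (3.5 equiv), AcOH (3.5 equiv), THF, 0 °C to rt
Reagents that add atoms: dimethyldioxirane, CC1(C)OO1
Why: Rubottom oxidation, in which the dioxirane should epoxidise the electron-rich silyl enol ether much faster than the prenyl alkene and from the face opposite to the C2 aryl group, which sets C3 as R (trans to the aryl group), after which buffered fluoride opens the silyloxy epoxide to the α-hydroxy ketone and cleaves both aryl silyl ethers.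

**Compound list**

1 | 2',4',6'-trihydroxyacetophenone | CC(=O)c1c(O)cc(O)cc1O | starting material
2 | prenyl bromide (1-bromo-3-methylbut-2-ene) | CC(C)=CCBr | starting material
3 | 1-[2,6-dihydroxy-4-(3-methylbut-2-en-1-yloxy)phenyl]ethan-1-one | CC(=O)c1c(O)cc(OCC=C(C)C)cc1O | intermediate
4 | tert-butyldimethyl(4-vinylphenoxy)silane | C=Cc1ccc(O[Si](C)(C)C(C)(C)C)cc1 | starting material
5 | allyl methyl carbonate | C=CCOC(=O)OC | starting material
6 | (E)-3-[4-(tert-butyldimethylsilyloxy)phenyl]prop-2-en-1-yl methyl carbonate | COC(=O)OC/C=C/c1ccc(O[Si](C)(C)C(C)(C)C)cc1 | intermediate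
7 | lithium 2-acetyl-3-hydroxy-5-(3-methylbut-2-en-1-yloxy)phenolate | CC(=O)c1c(O)cc(OCC=C(C)C)cc1[O-].[Li+] | intermediate
8 | 1-[2-({(1S)-1-[4-(tert-butyldimethylsilyloxy)phenyl]prop-2-en-1-yl}oxy)-6-hydroxy-4-(3-methylbut-2-en-1-yloxy)phenyl]ethan-1-one | CC(=O)c1c(O)cc(OCC=C(C)C)cc1O[C@H](c1ccc(O[Si](C)(C)C(C)(C)C)cc1)C=C | intermediate
9 | tert-butyl({1-[2-({(1S)-1-[4-(tert-butyldimethylsilyloxy)phenyl]prop-2-en-1-yl}oxy)-6-(tert-butyldimethylsilyloxy)-4-(3-methylbut-2-en-1-yloxy)phenyl]ethenyl}oxy)dimethylsilane | C=C(O[Si](C)(C)C(C)(C)C)c1c(O[Si](C)(C)C(C)(C)C)cc(OCC=C(C)C)cc1O[C@H](c1ccc(O[Si](C)(C)C(C)(C)C)cc1)C=C | intermediate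
10 | (2S)-4,5-bis(tert-butyldimethylsilyloxy)-2-[4-(tert-butyldimethylsilyloxy)phenyl]-7-(3-methylbut-2-en-1-yloxy)-2H-chromene | CC(C)=CCOc1cc(O[Si](C)(C)C(C)(C)C)c2c(c1)O[C@H](c1ccc(O[Si](C)(C)C(C)(C)C)cc1)C=C2O[Si](C)(C)C(C)(C)C | intermediate
11 | (1aR,2R,7bR)-7,7b-bis(tert-butyldimethylsilyloxy)-2-[4-(tert-butyldimethylsilyloxy)phenyl]-5-(3-methylbut-2-en-1-yloxy)-1a,7b-dihydro-2H-oxireno[2,3-c]chromene (the C3–C4 epoxide of 10, oxirane oxygen on the face opposite to the C2 aryl group) | CC(C)=CCOc1cc(O[Si](C)(C)C(C)(C)C)c2c(c1)O[C@H](c1ccc(O[Si](C)(C)C(C)(C)C)cc1)[C@H]3O[C@@]23O[Si](C)(C)C(C)(C)C | intermediate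
12 | (2R,3R)-3,5-dihydroxy-2-(4-hydroxyphenyl)-7-(3-methylbut-2-en-1-yloxy)-2,3-dihydro-4H-chromen-4-one (7-prenyloxyaromadendrin) | CC(C)=CCOc1cc(O)c2c(c1)O[C@H](c1ccc(O)cc1)[C@@H](O)C2=O | target

**Count**

Total steps: 6. Longest linear sequence: 5 steps (steps 1, 3, 4, 5 and 6).

**Steps most likely to fail, with fallbacks**

Step 5 (ring-closing metathesis). Ring closure onto the hindered, peri-flanked 1,1-disubstituted enol ether may be slow. Alkene isomerisation, cross-metathesis at the prenyl group or hydrolysis of the enol ether could then take over.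
The fallback sets out from compound 3, builds ring C by a chromone route instead, and comes back at compound 10.
- Heating 3 with N,N-dimethylformamide dimethyl acetal in toluene at 80 °C should give the enaminone (E)-3-(dimethylamino)-1-[2,6-dihydroxy-4-(3-methylbut-2-en-1-yloxy)phenyl]prop-2-en-1-one F1.
- Treatment with AcOH in CH2Cl2 should cyclise it, with loss of dimethylamine, to 5-hydroxy-7-(3-methylbut-2-en-1-yloxy)-4H-chromen-4-one F2.
- Asymmetric conjugate addition of 4-(tert-butyldimethylsilyloxy)phenylboronic acid should then set C2 and give the flavanone (2S)-2-[4-(tert-butyldimethylsilyloxy)phenyl]-5-hydroxy-7-(3-methylbut-2-en-1-yloxy)chroman-4-one F3. Conditions: Pd(OCOCF3)2, the antipode of 4-tert-butyl-2-(pyridin-2-yl)-4,5-dihydrooxazole that leads to 2S, NH4PF6, water, 1,2-dichloroethane, 60 °C.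
- TBSOTf and Et3N, as in step 4, should convert F3 into compound 10.

Step 3 (iridium-catalysed etherification). The acylphloroglucinol phenoxide may react at ring carbon instead of oxygen. The product may also reionise at iridium, with isomerisation of the branched ether to the linear one or erosion of the enantiomeric purity.
The fallback sets out from compound 3 and comes back at compound 8.
- 4-(tert-Butyldimethylsilyloxy)benzaldehyde and ethynylmagnesium bromide (THF, 0 °C) should give racemic 1-[4-(tert-butyldimethylsilyloxy)phenyl]prop-2-yn-1-ol F4.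
- Ac2O and pyridine should convert it into 1-[4-(tert-butyldimethylsilyloxy)phenyl]prop-2-yn-1-yl acetate F5.
- Copper-catalysed enantioselective propargylic etherification of 3 with F5 should give 1-[2-({(1S)-1-[4-(tert-butyldimethylsilyloxy)phenyl]prop-2-yn-1-yl}oxy)-6-hydroxy-4-(3-methylbut-2-en-1-yloxy)phenyl]ethan-1-one F6. It runs through a copper allenylidene; conditions: (CuOTf)2·C6H6, a chiral 2,6-bis(oxazolinyl)pyridine ligand, i-Pr2NEt, MeOH, −20 °C.
- Semihydrogenation of the terminal alkyne should give compound 8 and leave the trisubstituted prenyl alkene untouched. Conditions: H2, Pd on CaCO3 poisoned with Pb(OAc)2 (Lindlar catalyst), quinoline, EtOAc.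

Step 6 (Rubottom oxidation and desilylation). The dioxirane may also epoxidise the prenyl double bond or attack the enol ether from the face of the aryl group. The fluoride treatment may cause epimerisation or dehydrogenation towards the flavonol.
The fallback sets out from compound 10, replaces epoxidation by oxoammonium trapping with isolated intermediates, and comes back at compound 12.
- 2,2,6,6-Tetramethyl-1-oxopiperidin-1-ium tetrafluoroborate (1.0 equiv, CH2Cl2, −78 °C) should be trapped at C3 anti to the aryl group. This should give (2R,3R)-5-(tert-butyldimethylsilyloxy)-2-[4-(tert-butyldimethylsilyloxy)phenyl]-7-(3-methylbut-2-en-1-yloxy)-3-[(2,2,6,6-tetramethylpiperidin-1-yl)oxy]chroman-4-one F7.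
- Zinc dust in AcOH and THF should cleave the N–O bond to (2R,3R)-5-(tert-butyldimethylsilyloxy)-2-[4-(tert-butyldimethylsilyloxy)phenyl]-3-hydroxy-7-(3-methylbut-2-en-1-yloxy)chroman-4-one F8. At this stage a minor cis isomer could be equilibrated at C3 to the more stable trans compound.
- Bu4NF buffered with AcOH should then give compound 12.

**Further compounds**

F1 | step 5 | (E)-3-(dimethylamino)-1-[2,6-dihydroxy-4-(3-methylbut-2-en-1-yloxy)phenyl]prop-2-en-1-one | CN(C)/C=C/C(=O)c1c(O)cc(OCC=C(C)C)cc1O
F2 | step 5 | 5-hydroxy-7-(3-methylbut-2-en-1-yloxy)-4H-chromen-4-one | CC(C)=CCOc1cc(O)c2c(c1)occc2=O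
F3 | step 5 | (2S)-2-[4-(tert-butyldimethylsilyloxy)phenyl]-5-hydroxy-7-(3-methylbut-2-en-1-yloxy)chroman-4-one | CC(C)=CCOc1cc(O)c2c(c1)O[C@H](c1ccc(O[Si](C)(C)C(C)(C)C)cc1)CC2=O
F4 | step 3 | 1-[4-(tert-butyldimethylsilyloxy)phenyl]prop-2-yn-1-ol (racemic) | OC(C#C)c1ccc(O[Si](C)(C)C(C)(C)C)cc1
F5 | step 3 | 1-[4-(tert-butyldimethylsilyloxy)phenyl]prop-2-yn-1-yl acetate (racemic) | CC(=O)OC(C#C)c1ccc(O[Si](C)(C)C(C)(C)C)cc1
F6 | step 3 | 1-[2-({(1S)-1-[4-(tert-butyldimethylsilyloxy)phenyl]prop-2-yn-1-yl}oxy)-6-hydroxy-4-(3-methylbut-2-en-1-yloxy)phenyl]ethan-1-one | CC(=O)c1c(O)cc(OCC=C(C)C)cc1O[C@H](c1ccc(O[Si](C)(C)C(C)(C)C)cc1)C#C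
F7 | step 6 | (2R,3R)-5-(tert-butyldimethylsilyloxy)-2-[4-(tert-butyldimethylsilyloxy)phenyl]-7-(3-methylbut-2-en-1-yloxy)-3-[(2,2,6,6-tetramethylpiperidin-1-yl)oxy]chroman-4-one | CC(C)=CCOc1cc(O[Si](C)(C)C(C)(C)C)c2c(c1)O[C@H](c1ccc(O[Si](C)(C)C(C)(C)C)cc1)[C@@H](ON1C(C)(C)CCCC1(C)C)C2=O
F8 | step 6 | (2R,3R)-5-(tert-butyldimethylsilyloxy)-2-[4-(tert-butyldimethylsilyloxy)phenyl]-3-hydroxy-7-(3-methylbut-2-en-1-yloxy)chroman-4-one | CC(C)=CCOc1cc(O[Si](C)(C)C(C)(C)C)c2c(c1)O[C@H](c1ccc(O[Si](C)(C)C(C)(C)C)cc1)[C@@H](O)C2=O
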